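## Structural features

The target is a hirsutinolide-type sesquiterpene lactone; its carbons are numbered here as in germacranes: the ten-membered carbocycle is C1–C10, C11 carries C12 (lactone carbonyl) and C13 (CH2OAc), C14 is the methyl on C10 and C15 the methyl on C4. An oxygen atom bridges C1 and C4, so C1–C2–C3–C4–O is a 2-hydroxytetrahydrofuran (hemiketal at C1, quaternary ether carbon at C4) and the core is an 11-oxabicyclo[6.2.1]undecane. A γ-alkylidene butenolide O–C6(=C5)–C7=C11–C12(=O) is fused at C6/C7; it is the enol lactone of a C6 ketone, its C5=C6 bond is E (C4 and C7 cis in the ring), and the tetrasubstituted C7=C11 bond has C12 on the C6 side and C13 on the C8 side. The stereocentres are C1 (S), C4 (R), C8 (S, allylic, esterified by (E)-4-hydroxy-2-methylbut-2-enoic acid) and C10 (R); C1 and C10 are adjacent, C8 and C10 are 1,3-related, and C1 is tied to C4 by the one-atom bridge. In the open hydroxy-ketone form C1 and C6 are both ketones, 1,6-related along either arc of the ring, and the C4 oxygen, the C8 oxygen and the C10 methyl lie on one face. Fragile groups are the hemiketal (ketalization, dehydration), the enol lactone, and the 2-(acetoxymethyl)enoate, which loses acetate to bases and nucleophiles; two carboxylic esters forbid late hydrolysis. The real difficulty is the bridged ten-membered ring with three sp2 carbons, the remote quaternary C4 carbinol that must match C8/C10, and the defined tetrasubstituted C7=C11 bond.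

## Logic of the disconnections

27 ⇒ 26 ⇒ 24. The O–Si bond of the side chain is cut last. The C5=C6 enol-lactone bond is traced back to the C6 pseudo-acid hydroxyl and a C5 methylene in 24, since an enol lactone is a dehydrated γ-keto acid. The forward dehydration must act on the C6 hydroxyl and spare the C1 hemiketal hydroxyl.

24 ⇒ 22 (key). The 1,6-relationship of the C1 and C6 carbonyl carbons along both arcs is the retron of a doubly ring-fused alkene. The C1–O and C6–O bonds are removed and C1 is joined to C6 as a tetrasubstituted double bond, giving 22. In one sentence: ozonolysis of the ring-fusion alkene of 22 releases the ten-membered ring, and the two new carbonyls are captured at once by the C4 hydroxyl and the C12 carboxyl. The medium ring, the oxygen bridge and the C1 stereocentre become two fused six-membered rings with three stereocentres. The forward step needs ozone to choose C1=C6 over two electron-poor alkenes, and needs the C7=C11 geometry of 22 to place C12 next to C6.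

22 ⇒ 21 ⇒ 15 + 19 ⇒ 14. C12 is taken back to the aldehyde, the C8–O acyl bond is cut to 15 and 19, and the C13 acetate is removed to 14. Three hydroxyls of different class (primary, secondary, tertiary) allow the acyl groups to go on without protecting groups. The aldehyde is kept because earlier steps need it as an activating group.

14 ⇒ 13 ⇒ 12 ⇒ 11. The C4 hydroxyl of 14 is rejoined to C1 (retro β-elimination) to give the 7-oxanorbornane 13. Its C2–C3 bond is unsaturated in 12. In 12 the C4–C5 and C1–C6 bonds are cut in a retro-Diels–Alder sense to the furan 11. The furan oxygen of 11 is the bridging oxygen of 27, so the 2-hydroxy-5-methyltetrahydrofuran of the target is a dearomatized 2-methylfuran. The C1–C6 bond serves only as a template that closes ring B and lets C8 and C10 direct the quaternary C4; it is cut again in the key step. The cycloaddition must be exo with both tether substituents equatorial.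

11 ⇒ 10 ⇒ 8 ⇒ 5. The C11–C12 bond is cut (carbonylation of a vinyl iodide). The diol 10 is folded into the butenolide 8, whose ring proves that C13 is cis to C8. 8 is opened to the ynoate 5 by removing the vinyl group from C7 and iodine from C11 (syn addition across the triple bond). One ring thus fixes the geometry of the tetrasubstituted alkene.

5 ⇒ 3 + 4. The C7–C8 bond is cut to an aldehyde and methyl propiolate. C8 must be set by the catalyst because C10 is too far away to control it.

3 ⇒ 1 + 2. The C1–C10 bond is cut to 2-methylfuran and crotonaldehyde. One catalytic step buys C10 and delivers nine skeletal carbons.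

19 ⇒ 18 ⇒ 16 + 17. The side-chain alkene is cut by a Wittig disconnection.

## Other disconnections considered

Alternative 1: the first plan to come to mind is to close the ten-membered ring directly. The C7–C8 bond is cut, and the forward key step is an intramolecular Nozaki–Hiyama–Kishi addition of the vinyl iodide of seco-aldehyde A1 (hemiketal masked as methyl ketal) to its C8 aldehyde. The chosen plan is preferred for three reasons. The closure must form a ten-membered ring with three sp2 carbons against transannular strain. C8 would be created in the ring-closing event with no element to control it. The base- and nucleophile-sensitive alkylidene butenolide with its allylic acetate would have to survive the chromium reagent and a long linear sequence.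

Alternative 2: an anionic oxy-Cope ring expansion. The C3–C4 bond is cut and the C1–C6 bond restored, giving the 1-vinyl-2-alkenylcyclohexanol A2. The forward [3,3] shift would give the C1 ketone, the C5=C6 enol-lactone alkene and the C4 quaternary centre in one step. It is not chosen because divinylcyclohexanols of this kind react through chair transition states that give E ring alkenes, whereas the target needs the ring-cis C5=C6 bond. C4 would depend on the geometry of a tetrasubstituted enol ether. A tertiary potassium alkoxide next to a lactone on the fully substituted C6 invites acyl transfer. A2 also has two adjacent fully substituted stereocentres and is harder to make than 22.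

Alternative 3: a biomimetic end-game. The C4–O–C1 bridge and the C5=C6 bond are traced back to the 4,5-epoxy-1-ketone A3. The forward step is a base-induced vinylogous β-elimination from C6–H that opens the epoxide, followed by transannular hemiketalization. The step itself is attractive. But A3 still contains the ten-membered ring, so the ring problem is only moved. The epoxide would have to be placed stereoselectively on a flexible macrocycle, and the 1-ketone leaves C10 open to epimerization. The chosen plan sets C4 in a rigid tricycle instead.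

Key step: step 14

## Remarks

C6 of 24 forms as a mixture of hydroxyl epimers; both converge in step 15. For the two catalyst-controlled steps (1 and 2) the antipode of the catalyst is the one that gives the configuration drawn.

## Steps

Step 1
Reactants: 1 2-methylfuran; 2 (E)-but-2-enal
Product: 3 (3R)-3-(5-methylfuran-2-yl)butanal
Conditions: (2S,5S)-5-benzyl-2-tert-butyl-3-methylimidazolidin-4-one·CF3CO2H (20 mol %), CH2Cl2/i-PrOH, −40 °C
Reagents that add atoms: none
Why: Iminium-activated Friedel–Crafts conjugate alkylation of the electron-rich furan at its free α-position; the benzyl group of the imidazolidinone shields one face of the E-iminium ion, so C10 should be set as R by catalyst control, by analogy with pyrrole and indole alkylations of this catalyst class.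

Step 2
Reactants: 3 (3R)-3-(5-methylfuran-2-yl)butanal; 4 methyl prop-2-ynoate
Product: 5 methyl (4S,6R)-4-hydroxy-6-(5-methylfuran-2-yl)hept-2-ynoate
Conditions: Me2Zn, ProPhenol ligand (antipode that gives 4S, 20 mol %), Ph3P=O, toluene, 4 °C
Reagents that add atoms: none
Why: Zinc–ProPhenol asymmetric alkynylation of an aliphatic aldehyde; the dinuclear zinc catalyst binds the deprotonated alkyne and the aldehyde and should set C8 (S) under reagent control, the 1,3-related C10 centre being too remote to override it.

Step 3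
Reactants: 5 methyl (4S,6R)-4-hydroxy-6-(5-methylfuran-2-yl)hept-2-ynoate
Product: 8 (5S)-4-ethenyl-3-iodo-5-[(2R)-2-(5-methylfuran-2-yl)propyl]furan-2(5H)-one, via alkenylcopper adduct 6 (not isolated), via iodo hydroxy ester 7 (not isolated)
Conditions: CH2=CHMgBr, CuBr·SMe2, THF, −78 °C; I2, −78 to 0 °C; aq. NH4Cl/Na2S2O3
Reagents that add atoms: vinylmagnesium bromide C=C[Mg]Br; iodine II
Why: syn-Carbocupration of the ynoate puts vinyl on C7 and copper on C11 on the same side, and iodinolysis proceeds with retention. Only the isomer with the ester cis to the C8 alkoxide can lactonize, so the ring of 8 proves and locks the C7=C11 geometry (C13 carbonyl cis to C8, iodine cis to vinyl).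

Step 4
Reactants: 8 (5S)-4-ethenyl-3-iodo-5-[(2R)-2-(5-methylfuran-2-yl)propyl]furan-2(5H)-one
Product: 10 (2E,4S,6R)-3-ethenyl-2-iodo-6-(5-methylfuran-2-yl)hept-2-ene-1,4-diol, via lactol 9 (not isolated)
Conditions: i-Bu2AlH (4 equiv), CH2Cl2, −78 to 0 °C; Rochelle salt
Reagents that add atoms: none
Why: Hydride reduction of the butenolide through lactol 9 to the ene-1,4-diol should leave the vinyl iodide untouched; the double-bond geometry is carried over unchanged.

Step 5
Reactants: 10 (2E,4S,6R)-3-ethenyl-2-iodo-6-(5-methylfuran-2-yl)hept-2-ene-1,4-diol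
Product: 11 (2E)-2-(hydroxymethyl)-3-[(1S,3R)-1-hydroxy-3-(5-methylfuran-2-yl)butyl]penta-2,4-dienal
Conditions: Pd(PPh3)4 (5 mol %), CO (3 atm), Bu3SnH (slow addition), THF, 50 °C
Reagents that add atoms: carbon monoxide [C-]#[O+]
Why: Palladium-catalysed carbonylative formylation of the vinyl iodide (oxidative addition, CO insertion, hydride transfer from tin) with retention of geometry installs C12 as an aldehyde cis to the vinyl group; neither hydroxyl can reach the acyl–palladium carbon through a five- or six-membered ring, so no lactone should form.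

Step 6
Reactants: 11 (2E)-2-(hydroxymethyl)-3-[(1S,3R)-1-hydroxy-3-(5-methylfuran-2-yl)butyl]penta-2,4-dienal
Product: 12 (2E)-3-hydroxy-2-[(1S,2R,4S,6S,8S)-4-hydroxy-2,8-dimethyl-11-oxatricyclo[6.2.1.0(1,6)]undec-9-en-5-ylidene]propanal
Conditions: Me2AlCl (3.3 equiv), CH2Cl2, −78 to −20 °C; Rochelle salt at −20 °C
Reagents that add atoms: none
Why: Lewis-acid-promoted intramolecular furan Diels–Alder reaction: the aluminium-bound dienal makes the terminal C5=C6 vinyl group a vinylogous acceptor, and the 2,5-dialkylfuran adds across it (C4–C5 and C1–C6 bonds), closing ring B in the exo mode through a chair-like tether. With the C10 methyl equatorial (no allylic 1,3-strain with furan C2–H) and the C8 oxygen equatorial (held in an O8–Al–O13 chelate), the oxygen bridge forms on the face that gives C4 S, so C4 is relayed from C8 and C10 by substrate control.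

Step 7
Reactants: 12 (2E)-3-hydroxy-2-[(1S,2R,4S,6S,8S)-4-hydroxy-2,8-dimethyl-11-oxatricyclo[6.2.1.0(1,6)]undec-9-en-5-ylidene]propanal
Product: 13 (2E)-3-hydroxy-2-[(1R,2R,4S,6S,8R)-4-hydroxy-2,8-dimethyl-11-oxatricyclo[6.2.1.0(1,6)]undecan-5-ylidene]propanal
Conditions: KO2CN=NCO2K, AcOH, MeOH/CH2Cl2, 0 °C to rt
Reagents that add atoms: none
Why: Diimide reduces the strained disubstituted C2=C3 bond far faster than the tetrasubstituted enal and, unlike hydrazide sources, cannot condense with the aldehyde; saturation closes the paths to cycloreversion and to aromatization of ring A.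

Step 8
Reactants: 13 (2E)-3-hydroxy-2-[(1R,2R,4S,6S,8R)-4-hydroxy-2,8-dimethyl-11-oxatricyclo[6.2.1.0(1,6)]undecan-5-ylidene]propanal
Product: 14 (2E)-2-[(2S,4R,7R)-2,7-dihydroxy-4,7-dimethyl-3,4,5,6,7,8-hexahydronaphthalen-1(2H)-ylidene]-3-hydroxypropanal
Conditions: DBU (1.5 equiv), toluene, 0 °C to rt, short reaction time
Reagents that add atoms: none
Why: Vinylogous E1cB (retro-oxa-Michael) opening of the 7-oxanorbornane: the endo C6–H is γ to the aldehyde and antiperiplanar to the C1–O bond, so base should cleave the bridge with strain release. This gives the C1=C6 ring-fusion alkene and frees the C4 tertiary alcohol with its configuration untouched.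

Step 9
Reactants: 14 (2E)-2-[(2S,4R,7R)-2,7-dihydroxy-4,7-dimethyl-3,4,5,6,7,8-hexahydronaphthalen-1(2H)-ylidene]-3-hydroxypropanal
Product: 15 (2E)-2-[(2S,4R,7R)-2,7-dihydroxy-4,7-dimethyl-3,4,5,6,7,8-hexahydronaphthalen-1(2H)-ylidene]-3-oxopropyl acetate
Conditions: Ac2O (1.05 equiv), 2,4,6-collidine, CH2Cl2, −20 °C
Reagents that add atoms: acetic anhydride CC(=O)OC(C)=O
Why: Acetylation under a weak base should be selective for the primary allylic C13 hydroxyl over the hindered secondary C8 and the tertiary C4 hydroxyls.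

Step 10
Reactants: 16 2-[(tert-butyldimethylsilyl)oxy]acetaldehyde; 17 ethyl 2-(triphenyl-λ5-phosphanylidene)propanoate
Product: 18 ethyl (2E)-4-[(tert-butyldimethylsilyl)oxy]-2-methylbut-2-enoate
Conditions: CH2Cl2, rt
Reagents that add atoms: none
Why: Wittig olefination with a stabilized ylide should give the E-trisubstituted enoate.

Step 11
Reactants: 18 ethyl (2E)-4-[(tert-butyldimethylsilyl)oxy]-2-methylbut-2-enoate
Product: 19 (2E)-4-[(tert-butyldimethylsilyl)oxy]-2-methylbut-2-enoic acid
Conditions: LiOH, THF/H2O, rt; then 1 M HCl to pH 4 at 0 °C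
Reagents that add atoms: lithium hydroxide [Li+].[OH-]
Why: Saponification of the ethyl ester; the primary silyl ether should survive aqueous LiOH at room temperature and a brief cold acidification.

Step 12
Reactants: 15 (2E)-2-[(2S,4R,7R)-2,7-dihydroxy-4,7-dimethyl-3,4,5,6,7,8-hexahydronaphthalen-1(2H)-ylidene]-3-oxopropyl acetate; 19 (2E)-4-[(tert-butyldimethylsilyl)oxy]-2-methylbut-2-enoic acid
Product: 21 (1E,2S,4R,7R)-1-(1-acetoxy-3-oxopropan-2-ylidene)-7-hydroxy-4,7-dimethyl-1,2,3,4,5,6,7,8-octahydronaphthalen-2-yl (2E)-4-[(tert-butyldimethylsilyl)oxy]-2-methylbut-2-enoate, via mixed anhydride 20 (not isolated)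
Conditions: 2,4,6-trichlorobenzoyl chloride, Et3N, THF; then 15, DMAP, toluene, 0 °C to rt
Reagents that add atoms: none
Why: Yamaguchi esterification through mixed anhydride 20; only the secondary C8 hydroxyl should react (the tertiary C4 hydroxyl is inert), and C8 keeps its configuration because its C–O bond is not broken.

Step 13
Reactants: 21 the C8 ester aldehyde
Product: 22 (2E)-3-acetoxy-2-[(2S,4R,7R)-2-{[(2E)-4-[(tert-butyldimethylsilyl)oxy]-2-methylbut-2-enoyl]oxy}-7-hydroxy-4,7-dimethyl-3,4,5,6,7,8-hexahydronaphthalen-1(2H)-ylidene]propanoic acid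
Conditions: NaClO2, NaH2PO4, 2-methylbut-2-ene, t-BuOH/H2O, 0 °C
Reagents that add atoms: sodium chlorite [Na+].[O-]Cl=O
Why: Pinnick oxidation converts the enal to the acid without touching esters or silyl ether; the alkene scavenger removes hypochlorous acid before it can attack the electron-rich C1=C6 bond.

Step 14
Reactants: 22 the octalin dienoic acid
Product: 24 (1S,4R,8S,10R)-13-acetoxy-8-{[(2E)-4-[(tert-butyldimethylsilyl)oxy]-2-methylbut-2-enoyl]oxy}-1,6-dihydroxy-1,4-epoxygermacr-7(11)-en-12,6-olide (C6 epimers), via hydroperoxy ketal 23 (not isolated)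
Conditions: O3 (about 1 equiv), CH2Cl2, −78 °C, Sudan Red 7B end-point; then Me2S, −78 °C to rt
Reagents that add atoms: ozone [O-][O+]=O
Why: Ozone adds to the most electron-rich alkene, the tetrasubstituted C1=C6 ring-fusion bond, and the primary ozonide collapses by the Criegee mechanism to a C6 ketone and a C1 carbonyl oxide; the closest known reaction is the ozonolysis of Δ9,10-octalins to cyclodecane-1,6-diones. This one scission removes the bond shared by the two six-membered rings, so their ten peripheral carbons become the germacrane ring. The C4 hydroxyl captures the C1 carbonyl oxide by 5-exo-trig addition to give hydroperoxy ketal 23 (the tetrahydrofuran ring), which Me2S reduces to the hemiketal; the C12 carboxyl adds to the C6 ketone, again 5-exo-trig, to close the hydroxybutenolide. C1 is set by C4, because the one-atom oxygen bridge can span the ring only with C10 cis to C5, which is 1S. C6 forms as an epimeric mixture that is erased in step 15. The step needs ozone to choose C1=C6 over C7=C11 and over the side-chain enoate; both competitors carry a carbonyl group, and ozone is dosed to an indicator end-point. Because both carbonyl fragments are captured intramolecularly, intermolecular ozonides and peroxide oligomers should not build up.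

Step 15
Reactants: 24 the hemiketal hydroxybutenolide (C6 epimers)
Product: 26 (1S,4R,5E,8S,10R)-13-acetoxy-8-{[(2E)-4-[(tert-butyldimethylsilyl)oxy]-2-methylbut-2-enoyl]oxy}-1-hydroxy-1,4-epoxygermacra-5,7(11)-dien-12,6-olide, via O-acylisourea 25 (not isolated)
Conditions: DCC, Et3N (cat.), CH2Cl2, 0 °C to rt
Reagents that add atoms: none
Why: Enol lactonization: the base opens the pseudo-acid to the Z-keto carboxylate, DCC activates it as O-acylisourea 25, and the C6 enol, which can form only toward C5, is acylated intramolecularly. The bicyclic frame admits only the ring-cis (5E) alkene, and the tertiary hemiketal hydroxyl should not be acylated under these conditions.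

Step 16
Reactants: 26 the silyl-protected target
Product: 27 (1S,4R,5E,8S,10R)-13-acetoxy-1-hydroxy-8-{[(2E)-4-hydroxy-2-methylbut-2-enoyl]oxy}-1,4-epoxygermacra-5,7(11)-dien-12,6-olide (CNP0154520.1)
Conditions: HF·pyridine, pyridine, THF, 0 °C
Reagents that add atoms: none
Why: Fluoride cleavage of the primary allylic silyl ether under buffered, non-hydrolytic conditions that should spare the acetate, the enol lactone and the hemiketal.

## Compound list

1 | 2-methylfuran | Cc1ccco1 | starting material
2 | (E)-but-2-enal (crotonaldehyde) | C/C=C/C=O | starting material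
3 | (3R)-3-(5-methylfuran-2-yl)butanal | Cc1ccc(o1)[C@H](C)CC=O | intermediate
4 | methyl prop-2-ynoate | C#CC(=O)OC | starting material
5 | methyl (4S,6R)-4-hydroxy-6-(5-methylfuran-2-yl)hept-2-ynoate | Cc1ccc(o1)[C@H](C)C[C@H](O)C#CC(=O)OC | intermediate
6 | alkenylcopper adduct of 5 (bromomagnesium alkoxide; vinyl on C7, copper on C11, syn) | COC(=O)/C([Cu])=C(/C=C)[C@@H](O[Mg]Br)C[C@@H](C)c1ccc(C)o1 | intermediate
7 | methyl (2E,4S,6R)-3-ethenyl-4-hydroxy-2-iodo-6-(5-methylfuran-2-yl)hept-2-enoate | COC(=O)/C(I)=C(/C=C)[C@@H](O)C[C@@H](C)c1ccc(C)o1 | intermediate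
8 | (5S)-4-ethenyl-3-iodo-5-[(2R)-2-(5-methylfuran-2-yl)propyl]furan-2(5H)-one | Cc1ccc(o1)[C@H](C)C[C@@H]2OC(=O)C(I)=C2C=C | intermediate
9 | (5S)-4-ethenyl-3-iodo-5-[(2R)-2-(5-methylfuran-2-yl)propyl]-2,5-dihydrofuran-2-ol (lactol) | Cc1ccc(o1)[C@H](C)C[C@@H]2OC(O)C(I)=C2C=C | intermediate
10 | (2E,4S,6R)-3-ethenyl-2-iodo-6-(5-methylfuran-2-yl)hept-2-ene-1,4-diol | OC/C(I)=C(/C=C)[C@@H](O)C[C@@H](C)c1ccc(C)o1 | intermediate
11 | (2E)-2-(hydroxymethyl)-3-[(1S,3R)-1-hydroxy-3-(5-methylfuran-2-yl)butyl]penta-2,4-dienal | OC/C(C=O)=C(/C=C)[C@@H](O)C[C@@H](C)c1ccc(C)o1 | intermediate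
12 | (2E)-3-hydroxy-2-[(1S,2R,4S,6S,8S)-4-hydroxy-2,8-dimethyl-11-oxatricyclo[6.2.1.0(1,6)]undec-9-en-5-ylidene]propanal (exo cycloadduct) | OC/C(C=O)=C1/[C@@H]2C[C@@]3(C)C=C[C@@]2(O3)[C@H](C)C[C@@H]1O | intermediate
13 | (2E)-3-hydroxy-2-[(1R,2R,4S,6S,8R)-4-hydroxy-2,8-dimethyl-11-oxatricyclo[6.2.1.0(1,6)]undecan-5-ylidene]propanal | OC/C(C=O)=C1/[C@@H]2C[C@@]3(C)CC[C@@]2(O3)[C@H](C)C[C@@H]1O | intermediate
14 | (2E)-2-[(2S,4R,7R)-2,7-dihydroxy-4,7-dimethyl-3,4,5,6,7,8-hexahydronaphthalen-1(2H)-ylidene]-3-hydroxypropanal | OC/C(C=O)=C1/C2=C(CC[C@@](C)(O)C2)[C@H](C)C[C@@H]1O | intermediate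
15 | (2E)-2-[(2S,4R,7R)-2,7-dihydroxy-4,7-dimethyl-3,4,5,6,7,8-hexahydronaphthalen-1(2H)-ylidene]-3-oxopropyl acetate | CC(=O)OC/C(C=O)=C1/C2=C(CC[C@@](C)(O)C2)[C@H](C)C[C@@H]1O | intermediate
16 | 2-[(tert-butyldimethylsilyl)oxy]acetaldehyde | O=CCO[Si](C)(C)C(C)(C)C | starting material
17 | ethyl 2-(triphenyl-λ5-phosphanylidene)propanoate | CCOC(=O)C(C)=P(c1ccccc1)(c1ccccc1)c1ccccc1 | starting material
18 | ethyl (2E)-4-[(tert-butyldimethylsilyl)oxy]-2-methylbut-2-enoate | CCOC(=O)/C(C)=C/CO[Si](C)(C)C(C)(C)C | intermediate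
19 | (2E)-4-[(tert-butyldimethylsilyl)oxy]-2-methylbut-2-enoic acid | OC(=O)/C(C)=C/CO[Si](C)(C)C(C)(C)C | intermediate
20 | mixed anhydride of 19 with 2,4,6-trichlorobenzoic acid | O=C(OC(=O)c1c(Cl)cc(Cl)cc1Cl)/C(C)=C/CO[Si](C)(C)C(C)(C)C | intermediate
21 | (1E,2S,4R,7R)-1-(1-acetoxy-3-oxopropan-2-ylidene)-7-hydroxy-4,7-dimethyl-1,2,3,4,5,6,7,8-octahydronaphthalen-2-yl (2E)-4-[(tert-butyldimethylsilyl)oxy]-2-methylbut-2-enoate | CC(=O)OC/C(C=O)=C1/C2=C(CC[C@@](C)(O)C2)[C@H](C)C[C@@H]1OC(=O)/C(C)=C/CO[Si](C)(C)C(C)(C)C | intermediate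
22 | (2E)-3-acetoxy-2-[(2S,4R,7R)-2-{[(2E)-4-[(tert-butyldimethylsilyl)oxy]-2-methylbut-2-enoyl]oxy}-7-hydroxy-4,7-dimethyl-3,4,5,6,7,8-hexahydronaphthalen-1(2H)-ylidene]propanoic acid | CC(=O)OC/C(C(=O)O)=C1/C2=C(CC[C@@](C)(O)C2)[C@H](C)C[C@@H]1OC(=O)/C(C)=C/CO[Si](C)(C)C(C)(C)C | intermediate
23 | C1 hydroperoxy ketal of the ring-opened 6-oxo acid (1,4-epoxy bridge closed, C6 ketone, C12 acid) | CC(=O)OC/C(C(=O)O)=C1/C(=O)C[C@@]2(C)CC[C@](OO)(O2)[C@H](C)C[C@@H]1OC(=O)/C(C)=C/CO[Si](C)(C)C(C)(C)C | intermediate
24 | (1S,4R,8S,10R)-13-acetoxy-8-{[(2E)-4-[(tert-butyldimethylsilyl)oxy]-2-methylbut-2-enoyl]oxy}-1,6-dihydroxy-1,4-epoxygermacr-7(11)-en-12,6-olide (C6 epimers) | CC(=O)OCC1=C2C(O)(C[C@@]3(C)CC[C@](O)(O3)[C@H](C)C[C@@H]2OC(=O)/C(C)=C/CO[Si](C)(C)C(C)(C)C)OC1=O | intermediate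
25 | O-acylisourea of the ring-opened 6-oxo acid of 24 with DCC | CC(=O)OC/C(C(=O)OC(=NC1CCCCC1)NC1CCCCC1)=C1/C(=O)C[C@@]2(C)CC[C@](O)(O2)[C@H](C)C[C@@H]1OC(=O)/C(C)=C/CO[Si](C)(C)C(C)(C)C | intermediate
26 | (1S,4R,5E,8S,10R)-13-acetoxy-8-{[(2E)-4-[(tert-butyldimethylsilyl)oxy]-2-methylbut-2-enoyl]oxy}-1-hydroxy-1,4-epoxygermacra-5,7(11)-dien-12,6-olide | CC(=O)OCC1=C2/C(=C\[C@@]3(C)CC[C@](O)(O3)[C@H](C)C[C@@H]2OC(=O)/C(C)=C/CO[Si](C)(C)C(C)(C)C)OC1=O | intermediate
27 | (1S,4R,5E,8S,10R)-13-acetoxy-1-hydroxy-8-{[(2E)-4-hydroxy-2-methylbut-2-enoyl]oxy}-1,4-epoxygermacra-5,7(11)-dien-12,6-olide (CNP0154520.1) | CC(=O)OCC1=C2/C(=C\[C@@]3(C)CC[C@](O)(O3)[C@H](C)C[C@@H]2OC(=O)/C(C)=C/CO)OC1=O | target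

## Step count and least certain steps

Total: 16 steps. Longest linear sequence: 14 steps (steps 1–9 and 12–16); steps 10–11 make the side-chain acid.

Step 14 (key step). Ozone may be consumed beyond one equivalent and attack the side-chain enoate, or the carbonyl oxide may escape intramolecular capture and give peroxidic oligomers. Fallback, from 15 back to 26: the scission is run before the enoate is present. Pinnick oxidation of 15 gives the hydroxy acid F1. Ozonolysis with Me2S work-up gives the 8-hydroxy hemiketal pseudo-acid F2. DCC-mediated enol lactonization gives the 8-hydroxy alkylidene butenolide F3. Yamaguchi esterification of its secondary C8 hydroxyl with 19 (the tertiary hemiketal hydroxyl stays free) returns to the route at 26.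

Step 6. The vinylogous activation of the terminal alkene may be too weak for a useful rate or equilibrium. The Lewis acid may open the bridge of the unsaturated adduct, leading to dehydration and aromatization of ring A. Facial control would erode if the aluminium chelate does not form. Fallback, from 8 back to 14: the cycloaddition is run on the butenolide 8, whose lactone carbonyl binds the Lewis acid and whose ring holds the C8 oxygen in the plane of the C7=C11 bond. This gives the tetracyclic iodobutenolide adduct F4. Diimide gives the dihydro adduct F5. Base opens the bridge to the octalin iodobutenolide F6. i-Bu2AlH gives the iodo triol F7, and carbonylative formylation as in step 5 returns to the route at 14.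

Step 8. Deprotonation may occur at the equally γ-placed C8–H instead of C6–H, which would isomerize the γ-hydroxy enal to a 1,4-dicarbonyl compound. Prolonged base may also epimerize C10 through the extended enolate of the product. Fallback, from 13 back to 14: both hydroxyls are silylated (Et3SiOSO2CF3, 2,6-lutidine) to the bis(triethylsilyl) ether F8. The bridge is opened kinetically with KN(SiMe3)2 at −78 °C to the octalin bis(triethylsilyl) ether F9. HF·pyridine removes the silyl groups and returns to 14.

Step 2. The zinc alkoxide may enolize the aldehyde (self-aldol), and asymmetric induction with an unbranched aliphatic aldehyde may be incomplete. Fallback, from 3 back to 5: the lithium acetylide of 4 (LiN(SiMe3)2, THF, −78 °C) adds to 3 to give the C8-epimeric propargylic alcohol F10. Dess–Martin periodinane gives the ynone F11. Reduction with (S)-Alpine-Borane, a reagent-controlled ynone reduction, returns to 5.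

Step 15. The activated carboxyl or the reagent may react at the tertiary hemiketal hydroxyl (acylation, dehydration to an enol ether), and the base may displace the allylic acetate. Fallback, from 22 to 27: the hemiketal is formed last. The C4 hydroxyl of 22 is silylated (Et3SiOSO2CF3, 2,6-lutidine; aqueous work-up frees the acid) to the C4 triethylsilyl ether F12. Ozonolysis in CH2Cl2/MeOH with Me2S work-up gives the 1-ketone pseudo-acid F13. MsCl/Et3N dehydrates the pseudo-acid, with no hemiketal present, to the 1-oxo alkylidene butenolide F14. HF·pyridine removes both silyl groups, the C4 hydroxyl closes onto the C1 ketone, and the route ends at 27.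

## Further compounds

F1 | step 14 | (2E)-3-acetoxy-2-[(2S,4R,7R)-2,7-dihydroxy-4,7-dimethyl-3,4,5,6,7,8-hexahydronaphthalen-1(2H)-ylidene]propanoic acid | CC(=O)OC/C(C(=O)O)=C1/C2=C(CC[C@@](C)(O)C2)[C@H](C)C[C@@H]1O
F2 | step 14 | (1S,4R,8S,10R)-13-acetoxy-1,6,8-trihydroxy-1,4-epoxygermacr-7(11)-en-12,6-olide (C6 epimers) | CC(=O)OCC1=C2C(O)(C[C@@]3(C)CC[C@](O)(O3)[C@H](C)C[C@@H]2O)OC1=O
F3 | step 14 | (1S,4R,5E,8S,10R)-13-acetoxy-1,8-dihydroxy-1,4-epoxygermacra-5,7(11)-dien-12,6-olide | CC(=O)OCC1=C2/C(=C\[C@@]3(C)CC[C@](O)(O3)[C@H](C)C[C@@H]2O)OC1=O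
F4 | step 6 | exo cycloadduct of 8 (iodobutenolide fused to the oxanorbornene; C1–C6 and C4–C5 bonds formed) | IC1=C2[C@@H]3C[C@@]4(C)C=C[C@@]3(O4)[C@H](C)C[C@@H]2OC1=O
F5 | step 6 | 2,3-dihydro derivative of F4 (oxanorbornane) | IC1=C2[C@@H]3C[C@@]4(C)CC[C@@]3(O4)[C@H](C)C[C@@H]2OC1=O
F6 | step 6 | bridge-opened octalin iodobutenolide (C1=C6 alkene, free C4 hydroxyl) | IC1=C2C3=C(CC[C@@](C)(O)C3)[C@H](C)C[C@@H]2OC1=O
F7 | step 6 | (2S,4R,7R)-1-[(2E)-1-hydroxy-2-iodoethylidene-2-yl]octalin triol: (E)-2-iodo-2-[(2S,4R,7R)-2,7-dihydroxy-4,7-dimethyl-3,4,5,6,7,8-hexahydronaphthalen-1(2H)-ylidene]ethanol | OC/C(I)=C1/C2=C(CC[C@@](C)(O)C2)[C@H](C)C[C@@H]1O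
F8 | step 8 | bis(triethylsilyl) ether of 13 (C8 and C13 oxygens) | CC[Si](CC)(CC)OC/C(C=O)=C1/[C@@H]2C[C@@]3(C)CC[C@@]2(O3)[C@H](C)C[C@@H]1O[Si](CC)(CC)CC
F9 | step 8 | bis(triethylsilyl) ether of 14 (C8 and C13 oxygens) | CC[Si](CC)(CC)OC/C(C=O)=C1/C2=C(CC[C@@](C)(O)C2)[C@H](C)C[C@@H]1O[Si](CC)(CC)CC
F10 | step 2 | methyl (6R)-4-hydroxy-6-(5-methylfuran-2-yl)hept-2-ynoate (C4 epimers) | Cc1ccc(o1)[C@H](C)CC(O)C#CC(=O)OC
F11 | step 2 | methyl (6R)-6-(5-methylfuran-2-yl)-4-oxohept-2-ynoate | Cc1ccc(o1)[C@H](C)CC(=O)C#CC(=O)OC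
F12 | step 15 | C4 triethylsilyl ether of 22 | CC(=O)OC/C(C(=O)O)=C1/C2=C(CC[C@@](C)(O[Si](CC)(CC)CC)C2)[C@H](C)C[C@@H]1OC(=O)/C(C)=C/CO[Si](C)(C)C(C)(C)C
F13 | step 15 | (4R,8S,10R)-13-acetoxy-6-hydroxy-1-oxo-4-(triethylsilyloxy)-8-acyloxygermacr-7(11)-en-12,6-olide (C6 epimers; acyl = silylated side chain) | CC(=O)OCC1=C2C(O)(C[C@](C)(O[Si](CC)(CC)CC)CCC(=O)[C@H](C)C[C@@H]2OC(=O)/C(C)=C/CO[Si](C)(C)C(C)(C)C)OC1=O
F14 | step 15 | (4R,5E,8S,10R)-13-acetoxy-1-oxo-4-(triethylsilyloxy)-8-acyloxygermacra-5,7(11)-dien-12,6-olide (acyl = silylated side chain) | CC(=O)OCC1=C2/C(=C\[C@](C)(O[Si](CC)(CC)CC)CCC(=O)[C@H](C)C[C@@H]2OC(=O)/C(C)=C/CO[Si](C)(C)C(C)(C)C)OC1=O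
A1 | alternative 1 | seco aldehyde with C7 vinyl iodide and C1 methyl ketal (precursor for Nozaki–Hiyama–Kishi ring closure) | CC(=O)OCC1=C(I)/C(=C\[C@@]2(C)CC[C@](OC)(O2)[C@H](C)CC=O)OC1=O
A2 | alternative 2 | 1-vinyl-2-(2-silyloxyprop-1-enyl)cyclohexanol fused to the butenolide (oxy-Cope substrate) | C=C[C@@]1(O)[C@H](C)C[C@H](O[Si](C)(C)C(C)(C)C)C2=C(COC(C)=O)C(=O)O[C@]12/C=C(\C)O[Si](CC)(CC)CC
A3 | alternative 3 | 4,5-epoxy-1-oxogermacr-7(11)-en-12,6-olide with the C8 ester and C13 acetate in place | CC(=O)OCC1=C2[C@@H](OC(=O)/C(C)=C/CO)C[C@@H](C)C(=O)CC[C@@]3(C)O[C@@H]3[C@@H]2OC1=O
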